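Assumptions: the target is achiral 6-(3-hydroxy-3-methylbutyl)kaempferol, and flavone numbering is used throughout (O1, C2, C3, C4, C4a, C5 to C8, C8a; ring B primed). The (Z) descriptor written for 14, 15, 17 and 18 is the expected thermodynamic geometry; that double bond becomes C2=C3 of ring C, so an (E) contaminant would converge on the same flavone.

## The problem

The target is a flavonol whose ring A is pentasubstituted: oxygen at C5 and C7, a 3-hydroxy-3-methylbutyl chain between them at C6, and only C8 unsubstituted. It has no stereocentre, so the task is one of regiochemistry: the chain must sit at C6 and not C8, and an oxygen must be present at C3. The tertiary alcohol is three carbons from ring A and flanked by two phenolic oxygens. Acid would ionise it and close a 2,2-dimethylchroman onto O5 or O7, or dehydrate it, so no acidic deprotection is acceptable at the end. The free polyphenolic flavonol is also oxidised by air in base, so the last step should be neutral. Hydrogenolysis of benzyl-type groups meets this, and in turn forbids a reducible side chain. The C3 oxygen is best carried in from the start, because peroxide oxidation of a 2'-hydroxychalcone (Algar–Flynn–Oyamada) tends to give aurones when the ring A position next to the carbonyl bears an oxygen, as C5 does here. The feature that opens the key step is that the C8a–O1 and C4a–C4 bonds are adjacent on ring A and C4a is next to the C5 oxygen. That is the polarity of a 3-alkoxyaryne: an oxygen nucleophile is taken up at the carbon remote from the alkoxy group, and a carbon electrophile at the carbon next to it. Ring A can also be drawn from a mirror-symmetric phloroglucinol diether, so the C6/C8 question is settled while the two positions are still identical.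

## Retrosynthesis

**20 from 19.** The last operation cuts five O–C bonds: four benzyl ethers (O3, O5, O7, O4') and the benzyloxymethyl (BOM) acetal on the tertiary alcohol. One neutral hydrogenolysis of the flavone 19 does this without exposing the tertiary alcohol to acid or the flavonol to base. A silyl ether on the tertiary alcohol would need a separate fluoride step and might not survive hot CsF in the key step, so BOM is preferred. The forward step must leave the C2=C3 bond and the C4 carbonyl of the pyranone untouched.

**19 from 18.** Ring C is opened at O1–C2 and two hydrogens are added, giving the 2'-hydroxy-α-benzyloxychalcone 18. Cutting here keeps the C3 oxygen in place as the α-benzyloxy group, so no oxygen has to be introduced at C3 later and the aurone problem is avoided. The forward step is a 6-endo O–C closure with loss of two hydrogens, for which catalysis by divalent palladium under O2 is mild enough for the acetal and benzyl ethers.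

**18 from 11 and 15 (key disconnection).** The C8a–O1 and C4a–C4 bonds are cut together, giving the 2-(trimethylsilyl)aryl triflate 11 and the α-benzyloxycinnamic acid 15. The neighbouring options are weaker. A Friedel–Crafts acylation would put a hindered acyl group between two oxygens under Lewis acids that the BOM and benzyl groups do not tolerate. A Claisen–Schmidt route would need a ring A acetophenone with three differentiated phenols. The aryne insertion forms both bonds in one convergent step and differentiates O1 (free hydroxyl) from O5 and O7 (benzyl) automatically. It asks that the carboxylate add only to the aryne carbon remote from the C5 benzyloxy group and that the acyl shift outrun protonation.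

**15 from 12 and 13.** The Cα=Cβ bond is cut to methyl 2-(benzyloxy)acetate 12 and 4-(benzyloxy)benzaldehyde 13, both commercial. The forward reaction is an aldol condensation with saponification in the same pot, through ester 14.

**11 from 8, 8 from 7.** The C–Si and O–S bonds of 11 trace back to the ortho-bromophenol 8 by the silylation, retro-Brook, triflation sequence, and the C–Br bond to phenol 7. Phenol 7 is mirror-symmetric about the O1/chain axis and its para position is blocked, so bromination can give only one monobromide.

**7 from 6, 6 from 5, 5 from 2 and 3, 2 from 1.** The phenol 7 comes from silyl ether 6 and the BOM ether 6 from tertiary alcohol 5. The aryl–CH2 bond of 5 is cut to the aryllithium 4 (from silyl ether 2) and 2,2-dimethyloxetane 3, which delivers the whole chain with its tertiary hydroxyl in one step. The bulky triisopropylsilyl group on 3,5-bis(benzyloxy)phenol 1 neither directs nor permits metalation next to it, so lithiation is confined to the position between the two benzyloxy groups. The forward sequence needs that site selectivity and an SN2 opening of the oxetane at its CH2 terminus.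

## Roads not taken

**Alternative 1:** Ring C is cut at O1–C8a. The enolate oxygen of the 2-benzyloxy-1,3-diketone A2 displaces an ortho bromide under CuI, 1,10-phenanthroline and K2CO3, giving the tetra-O-benzyl-6-prenylkaempferol A1.
- Merits: the heterocycle closes in the key step at the flavone oxidation level, so no oxidation follows. The ring A pattern comes from a symmetric 5-bromoresorcinol diether. Intramolecular O-arylation of 2-haloaryl diketones under monovalent copper is well established.
- Weak points: the difficulty moves into A2. Its ketone sits between a bromine and a benzyloxy group on a ring that also carries a prenyl group. Lithiation is excluded by the bromide, and Lewis-acid acylation by the prenyl and benzyl groups. C-aroylation of the α-benzyloxy ketone must also beat O-acylation. After A1 the prenyl group still has to be hydrated before hydrogenolysis, so the endgame is no shorter.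
- Comparison: its ring closure is probably more certain than a crowded aryne insertion and needs no oxidant. Against that, the chosen plan forms two skeletal bonds in a convergent union and draws both partners from short, conventional sequences.

**Alternative 2:** Ring C is cut at C3–C4. A triazolium-derived carbene with DBU would join the two aldehydes of A4 in an intramolecular benzoin reaction to give the 3-hydroxyflavanone A3.
- Merits: the C3 oxygen appears as a free hydroxyl with no protecting group, the conditions are mild enough for an unprotected tertiary alcohol, and the endgame after A3 (dehydrogenation, hydrogenolysis) is as short as the chosen one.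
- Weak points: A4 contains an aldehyde whose α-carbon bears both an aryl group and an aryloxy leaving group. Carbene addition to that aldehyde is expected to expel the phenoxide and form an acyl azolium enolate, leading to a redox ester and not a benzoin. Enolisation by DBU and the crowded 2,6-dioxygenated aryl aldehyde as acyl-anion donor add to the doubt. The two stereocentres made are destroyed again.
- Comparison: it is more economical in protecting groups, but it relies on a fragile precursor with a built-in decomposition pathway. The chosen plan has stable intermediates and a regiochemical outcome with direct precedent.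

**Alternative 3:** Ring A is cut at C5–C6, C7–C8 and C4a–C5. Irradiation of the pyranonyl diazoketone A6 would give a vinylketene by Wolff rearrangement. This would add the siloxyalkyne A7, and ring opening and 6π closure would then give the flavonol derivative A5 with free 5-OH and silylated O7.
- Merits: three bonds and the whole pentasubstituted ring A form in one step. Regiochemistry is dictated by the polarised ynol ether, which also brings in the C6 chain, and ring C arrives at its final oxidation level.
- Weak points: A6 requires a γ-pyrone carrying an acyl side chain at C6, a multi-step heterocycle synthesis. γ-Pyrones have their own photochemistry in the same wavelength range. A7 needs an ynolate silylation and is moisture-sensitive. Three kinds of protecting group must then be removed in at least two steps.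
- Comparison: it is the most powerful ring construction of the four. The chosen plan sets against it a ring A taken from a commercial phloroglucinol derivative and much shorter fragment syntheses.

Key step: step 8

## Route

Step 1
Reactants: 1 3,5-bis(benzyloxy)phenol
Product: 2 [3,5-bis(benzyloxy)phenoxy]triisopropylsilane
Conditions: TIPSCl, imidazole, DMF, rt
Reagents that add atoms: triisopropylsilyl chloride, CC(C)[Si](Cl)(C(C)C)C(C)C
Why: Silylation of a phenol; the bulky silyl ether masks O1 through the organolithium step and, as a poor ligand for lithium, leaves the position between the two benzyloxy groups as the only site for directed metalation.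

Step 2
Reactants: 2 [3,5-bis(benzyloxy)phenoxy]triisopropylsilane; 3 2,2-dimethyloxetane
Product: 5 4-[2,6-bis(benzyloxy)-4-(triisopropylsilyloxy)phenyl]-2-methylbutan-2-ol, via aryllithium 4 (not isolated)
Conditions: n-BuLi, THF, 0 °C; then 3, BF3·OEt2, −78 °C; aqueous work-up
Reagents that add atoms: none
Why: Directed ortho-metalation between two cooperating alkoxy groups, then Lewis-acid-assisted SN2 opening of the oxetane at its unsubstituted CH2 by the aryllithium; this places the complete side chain with its tertiary hydroxyl on the future C6 in one step.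

Step 3
Reactants: 5 4-[2,6-bis(benzyloxy)-4-(triisopropylsilyloxy)phenyl]-2-methylbutan-2-ol
Product: 6 {3,5-bis(benzyloxy)-4-[3-(benzyloxymethoxy)-3-methylbutyl]phenoxy}triisopropylsilane
Conditions: BnOCH2Cl, i-Pr2NEt, Bu4NI (cat.), ClCH2CH2Cl, 50 °C
Reagents that add atoms: benzyl chloromethyl ether, ClCOCc1ccccc1
Why: Alkoxymethylation of a tertiary alcohol with a reactive chloromethyl ether under amine base; the BOM acetal should withstand fluoride, butyllithium, hot CsF and the aerobic palladium step, and leaves with the benzyl ethers in the final hydrogenolysis.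

Step 4
Reactants: 6 {3,5-bis(benzyloxy)-4-[3-(benzyloxymethoxy)-3-methylbutyl]phenoxy}triisopropylsilane
Product: 7 3,5-bis(benzyloxy)-4-[3-(benzyloxymethoxy)-3-methylbutyl]phenol
Conditions: Bu4NF, THF, 0 °C; aqueous work-up
Reagents that add atoms: none
Why: Fluoride cleavage of an aryl silyl ether, fast at 0 °C because phenoxide leaves silicon readily; benzyl ethers and the BOM acetal are inert to fluoride.

Step 5
Reactants: 7 3,5-bis(benzyloxy)-4-[3-(benzyloxymethoxy)-3-methylbutyl]phenol
Product: 8 3,5-bis(benzyloxy)-4-[3-(benzyloxymethoxy)-3-methylbutyl]-2-bromophenol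
Conditions: NBS (1 equiv), CH2Cl2, −78 to 0 °C
Reagents that add atoms: N-bromosuccinimide, O=C1CCC(=O)N1Br
Why: Electrophilic ortho-bromination of a phenol; the para position is blocked by the chain and the two ortho positions are related by the mirror plane, so only one monobromide can form, and one equivalent at low temperature should limit dibromination.

Step 6
Reactants: 8 3,5-bis(benzyloxy)-4-[3-(benzyloxymethoxy)-3-methylbutyl]-2-bromophenol
Product: 11 3,5-bis(benzyloxy)-4-[3-(benzyloxymethoxy)-3-methylbutyl]-2-(trimethylsilyl)phenyl trifluoromethanesulfonate, via trimethylsilyl ether 9 (not isolated), via lithium 2-silylphenoxide 10 (not isolated)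
Conditions: (Me3Si)2NH, THF, 65 °C, then evaporation; n-BuLi, THF, −78 °C; Tf2O, −78 °C
Reagents that add atoms: hexamethyldisilazane, C[Si](C)(C)N[Si](C)(C)C; trifluoromethanesulfonic anhydride, O=S(=O)(OS(=O)(=O)C(F)(F)F)C(F)(F)F
Why: Standard one-pot route from ortho-bromophenols to 2-(trimethylsilyl)aryl triflates: O-silylation, bromine–lithium exchange (faster at −78 °C than any benzylic deprotonation), retro-Brook 1,3 O-to-C silyl shift and triflation of the resulting phenoxide.

Step 7
Reactants: 12 methyl 2-(benzyloxy)acetate; 13 4-(benzyloxy)benzaldehyde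
Product: 15 (Z)-2-(benzyloxy)-3-[4-(benzyloxy)phenyl]acrylic acid, via methyl ester 14 (not isolated)
Conditions: NaOMe, MeOH, 65 °C; then aq. NaOH, 65 °C; then HCl
Reagents that add atoms: sodium hydroxide, [Na+].[OH-]
Why: Claisen–Schmidt-type aldol condensation of an alkoxyacetate enolate with a non-enolisable aryl aldehyde, with E1cB loss of water; equilibrating alkoxide conditions should favour the (Z) isomer, in which the aryl group is trans to the carboxyl, and the ester is saponified in the same pot.

Step 8
Reactants: 11 3,5-bis(benzyloxy)-4-[3-(benzyloxymethoxy)-3-methylbutyl]-2-(trimethylsilyl)phenyl trifluoromethanesulfonate; 15 (Z)-2-(benzyloxy)-3-[4-(benzyloxy)phenyl]acrylic acid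
Product: 18 (Z)-2-(benzyloxy)-3-[4-(benzyloxy)phenyl]-1-{2,4-bis(benzyloxy)-3-[3-(benzyloxymethoxy)-3-methylbutyl]-6-hydroxyphenyl}prop-2-en-1-one, via aryne 16 (not isolated), via cesium aryl anion ester 17 (not isolated)
Conditions: CsF (excess), THF, 125 °C (sealed tube); aqueous work-up
Reagents that add atoms: none
Why: Excess CsF first converts 15 into its cesium carboxylate, and fluoride attack on silicon with loss of triflate then releases the 3-benzyloxyaryne 16. The carboxylate oxygen adds to the aryne carbon remote from the adjacent benzyloxy group, which puts the negative charge on the carbon next to that oxygen (17), where it is stabilised inductively. This aryl anion attacks its own ester carbonyl through a four-membered transition structure that opens to the ketone phenoxide, an anionic 1,3 O-to-C acyl shift. The closest known reaction type is the insertion of arynes from 2-(trimethylsilyl)aryl triflates into the C–O bond of carboxylic acids, α,β-unsaturated ones included, to give ortho-hydroxyaryl ketones. No ring is closed (the four-membered ring is transient only) and no stereocentre is made; the alkene geometry of 15 is expected to carry over. The regioselectivity needed is secured by the inductive and distorting effect of the flanking benzyloxy group, which should override the weak opposing bias of the remote one, and by attack at the carbon whose neighbour is only a hydrogen. The chemoselectivity needed is acyl shift before protonation, favoured by the aprotic medium, the pre-formed carboxylate and the high temperature; conjugate attack at the β-carbon is disfavoured by the s-trans ester geometry, which holds that carbon away from the anion. Ring C should stay open because the product is a chelated cesium phenoxide and the α-alkoxy enone is a poor Michael acceptor.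

Step 9
Reactants: 18 (Z)-2-(benzyloxy)-3-[4-(benzyloxy)phenyl]-1-{2,4-bis(benzyloxy)-3-[3-(benzyloxymethoxy)-3-methylbutyl]-6-hydroxyphenyl}prop-2-en-1-one
Product: 19 3,5,7-tris(benzyloxy)-2-[4-(benzyloxy)phenyl]-6-[3-(benzyloxymethoxy)-3-methylbutyl]-4H-chromen-4-one
Conditions: Pd(OCOCF3)2 (10 mol %), 5-nitro-1,10-phenanthroline (20 mol %), DMSO, O2 (1 atm), 100 °C
Reagents that add atoms: none
Why: Aerobic oxidative cyclisation of a 2'-hydroxychalcone catalysed by divalent palladium: 6-endo oxypalladation of the enone by the phenol and β-hydride elimination from C2 give the chromen-4-one, and O2 reoxidises zerovalent palladium. Any flavanone formed by conjugate addition should be dehydrogenated by the same catalyst through its palladium enolate, so both paths converge on 19.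

Step 10
Reactants: 19 3,5,7-tris(benzyloxy)-2-[4-(benzyloxy)phenyl]-6-[3-(benzyloxymethoxy)-3-methylbutyl]-4H-chromen-4-one
Product: 20 3,5,7-trihydroxy-6-(3-hydroxy-3-methylbutyl)-2-(4-hydroxyphenyl)-4H-chromen-4-one
Conditions: H2 (1 atm), 10% Pd/C, EtOAc–MeOH, rt
Reagents that add atoms: none
Why: Hydrogenolysis of four benzyl ethers and of the benzyl group of the BOM acetal, whose hemiacetal then loses formaldehyde, all under neutral conditions that spare the tertiary alcohol. The C2=C3 bond is part of a vinylogous ester and is not expected to be reduced at atmospheric pressure.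

## Compound list

1 | 3,5-bis(benzyloxy)phenol | Oc1cc(OCc2ccccc2)cc(OCc2ccccc2)c1 | starting material
2 | [3,5-bis(benzyloxy)phenoxy]triisopropylsilane | CC(C)[Si](Oc1cc(OCc2ccccc2)cc(OCc2ccccc2)c1)(C(C)C)C(C)C | intermediate
3 | 2,2-dimethyloxetane | CC1(C)CCO1 | starting material
4 | [2,6-bis(benzyloxy)-4-(triisopropylsilyloxy)phenyl]lithium | [Li]c1c(OCc2ccccc2)cc(O[Si](C(C)C)(C(C)C)C(C)C)cc1OCc1ccccc1 | intermediate (not isolated)
5 | 4-[2,6-bis(benzyloxy)-4-(triisopropylsilyloxy)phenyl]-2-methylbutan-2-ol | CC(C)(O)CCc1c(OCc2ccccc2)cc(O[Si](C(C)C)(C(C)C)C(C)C)cc1OCc1ccccc1 | intermediate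
6 | {3,5-bis(benzyloxy)-4-[3-(benzyloxymethoxy)-3-methylbutyl]phenoxy}triisopropylsilane | CC(C)(OCOCc1ccccc1)CCc1c(OCc2ccccc2)cc(O[Si](C(C)C)(C(C)C)C(C)C)cc1OCc1ccccc1 | intermediate
7 | 3,5-bis(benzyloxy)-4-[3-(benzyloxymethoxy)-3-methylbutyl]phenol | CC(C)(OCOCc1ccccc1)CCc1c(OCc2ccccc2)cc(O)cc1OCc1ccccc1 | intermediate
8 | 3,5-bis(benzyloxy)-4-[3-(benzyloxymethoxy)-3-methylbutyl]-2-bromophenol | CC(C)(OCOCc1ccccc1)CCc1c(OCc2ccccc2)cc(O)c(Br)c1OCc1ccccc1 | intermediate
9 | {3,5-bis(benzyloxy)-4-[3-(benzyloxymethoxy)-3-methylbutyl]-2-bromophenoxy}trimethylsilane | CC(C)(OCOCc1ccccc1)CCc1c(OCc2ccccc2)cc(O[Si](C)(C)C)c(Br)c1OCc1ccccc1 | intermediate (not isolated)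
10 | lithium 3,5-bis(benzyloxy)-4-[3-(benzyloxymethoxy)-3-methylbutyl]-2-(trimethylsilyl)phenoxide | [Li+].CC(C)(OCOCc1ccccc1)CCc1c(OCc2ccccc2)cc([O-])c([Si](C)(C)C)c1OCc1ccccc1 | intermediate (not isolated)
11 | 3,5-bis(benzyloxy)-4-[3-(benzyloxymethoxy)-3-methylbutyl]-2-(trimethylsilyl)phenyl trifluoromethanesulfonate | CC(C)(OCOCc1ccccc1)CCc1c(OCc2ccccc2)cc(OS(=O)(=O)C(F)(F)F)c([Si](C)(C)C)c1OCc1ccccc1 | intermediate
12 | methyl 2-(benzyloxy)acetate | COC(=O)COCc1ccccc1 | starting material
13 | 4-(benzyloxy)benzaldehyde | O=Cc1ccc(OCc2ccccc2)cc1 | starting material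
14 | methyl (Z)-2-(benzyloxy)-3-[4-(benzyloxy)phenyl]acrylate | COC(=O)/C(OCc1ccccc1)=C/c1ccc(OCc2ccccc2)cc1 | intermediate (not isolated)
15 | (Z)-2-(benzyloxy)-3-[4-(benzyloxy)phenyl]acrylic acid | OC(=O)/C(OCc1ccccc1)=C/c1ccc(OCc2ccccc2)cc1 | intermediate
16 | 3,5-bis(benzyloxy)-4-[3-(benzyloxymethoxy)-3-methylbutyl]-1,2-didehydrobenzene (aryne) | CC(C)(OCOCc1ccccc1)CCC1=C(OCc2ccccc2)C#CC=C1OCc1ccccc1 | intermediate (not isolated)
17 | cesium 2,4-bis(benzyloxy)-3-[3-(benzyloxymethoxy)-3-methylbutyl]-6-{[(Z)-2-(benzyloxy)-3-(4-(benzyloxy)phenyl)acryloyl]oxy}benzenide | [Cs+].CC(C)(OCOCc1ccccc1)CCc1c(OCc2ccccc2)cc(OC(=O)/C(OCc2ccccc2)=C/c2ccc(OCc3ccccc3)cc2)[c-]c1OCc1ccccc1 | intermediate (not isolated)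
18 | (Z)-2-(benzyloxy)-3-[4-(benzyloxy)phenyl]-1-{2,4-bis(benzyloxy)-3-[3-(benzyloxymethoxy)-3-methylbutyl]-6-hydroxyphenyl}prop-2-en-1-one | CC(C)(OCOCc1ccccc1)CCc1c(OCc2ccccc2)cc(O)c(C(=O)/C(OCc2ccccc2)=C/c2ccc(OCc3ccccc3)cc2)c1OCc1ccccc1 | intermediate
19 | 3,5,7-tris(benzyloxy)-2-[4-(benzyloxy)phenyl]-6-[3-(benzyloxymethoxy)-3-methylbutyl]-4H-chromen-4-one | CC(C)(OCOCc1ccccc1)CCc1c(OCc2ccccc2)cc2oc(-c3ccc(OCc4ccccc4)cc3)c(OCc3ccccc3)c(=O)c2c1OCc1ccccc1 | intermediate
20 | 3,5,7-trihydroxy-6-(3-hydroxy-3-methylbutyl)-2-(4-hydroxyphenyl)-4H-chromen-4-one (CNP0250430.0) | CC(C)(O)CCc1c(O)cc2oc(-c3ccc(O)cc3)c(O)c(=O)c2c1O | target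

## Step count and risk

Total steps: 10. Longest linear sequence: 9 (steps 1 to 6 and 8 to 10, from 1); step 7 is a one-step branch.

**Step 8 (key step).** The aryl anion 17 may be protonated by bifluoride or adventitious proton sources before the acyl shift, so that the reaction stops at O-arylation. The product phenoxide may also add to a second aryne, and partial conjugate closure of ring C may occur. The fallback generates the same ortho-metalated aryl ester by halogen–metal exchange. It sets out from 8 and 15: Steglich esterification (DCC, DMAP, CH2Cl2) should give 3,5-bis(benzyloxy)-4-[3-(benzyloxymethoxy)-3-methylbutyl]-2-bromophenyl (Z)-2-(benzyloxy)-3-[4-(benzyloxy)phenyl]acrylate F1. Bromine–lithium exchange with n-BuLi in THF at −100 °C should then trigger the same anionic 1,3 O-to-C acyl shift, and the route is rejoined at 18.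

**Step 2.** Deprotonation at a benzylic ether position (leading to 1,2-Wittig rearrangement) may compete with ring metalation. The BF3-complexed gem-dimethyl oxetane may also ionise at its tertiary carbon before the hindered aryllithium attacks. The fallback sets out from 2 through aryllithium 4, kept at 0 °C or below: transmetalation with CuBr·SMe2 and alkylation with prenyl bromide should give [3,5-bis(benzyloxy)-4-(3-methylbut-2-en-1-yl)phenoxy]triisopropylsilane F2. Mukaiyama hydration (Co(acac)2, PhSiH3, O2, i-PrOH) should then add water in the Markovnikov sense and rejoin the route at 5.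

**Step 9.** Oxypalladation of the electron-rich, α-alkoxy-substituted enone may be slow, and electrophilic palladation at the unsubstituted C8 of ring A may lead to oxidative coupling. The fallback separates closure from oxidation. It sets out from 18: conjugate closure (NaOAc, EtOH, reflux) should give 3,5,7-tris(benzyloxy)-2-[4-(benzyloxy)phenyl]-6-[3-(benzyloxymethoxy)-3-methylbutyl]chroman-4-one F3 (racemic, mixture of 2,3-diastereomers). Dehydrogenation with DDQ in dioxane at 90 °C should then rejoin the route at 19.

**Step 7.** Self-condensation of the ester and retro-aldol cleavage may outrun dehydration with the electron-rich aldehyde. The fallback is stepwise and sets out from 12 and 13. A lithium enolate aldol (LDA, THF, −78 °C) should give methyl 2-(benzyloxy)-3-[4-(benzyloxy)phenyl]-3-hydroxypropanoate F4 (mixture of diastereomers). Mesylation (MsCl, Et3N) should give methyl 2-(benzyloxy)-3-[4-(benzyloxy)phenyl]-3-(methylsulfonyloxy)propanoate F5. Elimination with DBU rejoins the route at 14, which is saponified to 15 as in step 7.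

## Further compounds

F1 | step 8 | 3,5-bis(benzyloxy)-4-[3-(benzyloxymethoxy)-3-methylbutyl]-2-bromophenyl (Z)-2-(benzyloxy)-3-[4-(benzyloxy)phenyl]acrylate | CC(C)(OCOCc1ccccc1)CCc1c(OCc2ccccc2)cc(OC(=O)/C(OCc2ccccc2)=C/c2ccc(OCc3ccccc3)cc2)c(Br)c1OCc1ccccc1
F2 | step 2 | [3,5-bis(benzyloxy)-4-(3-methylbut-2-en-1-yl)phenoxy]triisopropylsilane | CC(C)=CCc1c(OCc2ccccc2)cc(O[Si](C(C)C)(C(C)C)C(C)C)cc1OCc1ccccc1
F3 | step 9 | 3,5,7-tris(benzyloxy)-2-[4-(benzyloxy)phenyl]-6-[3-(benzyloxymethoxy)-3-methylbutyl]chroman-4-one (racemic, mixture of diastereomers) | CC(C)(OCOCc1ccccc1)CCc1c(OCc2ccccc2)cc2OC(c3ccc(OCc4ccccc4)cc3)C(OCc3ccccc3)C(=O)c2c1OCc1ccccc1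
F4 | step 7 | methyl 2-(benzyloxy)-3-[4-(benzyloxy)phenyl]-3-hydroxypropanoate (mixture of diastereomers) | COC(=O)C(OCc1ccccc1)C(O)c1ccc(OCc2ccccc2)cc1
F5 | step 7 | methyl 2-(benzyloxy)-3-[4-(benzyloxy)phenyl]-3-(methylsulfonyloxy)propanoate (mixture of diastereomers) | COC(=O)C(OCc1ccccc1)C(OS(C)(=O)=O)c1ccc(OCc2ccccc2)cc1
A1 | alternative 1 | 3,5,7-tris(benzyloxy)-2-[4-(benzyloxy)phenyl]-6-(3-methylbut-2-en-1-yl)-4H-chromen-4-one | CC(C)=CCc1c(OCc2ccccc2)cc2oc(-c3ccc(OCc4ccccc4)cc3)c(OCc3ccccc3)c(=O)c2c1OCc1ccccc1
A2 | alternative 1 | 1-[2,4-bis(benzyloxy)-6-bromo-3-(3-methylbut-2-en-1-yl)phenyl]-2-(benzyloxy)-3-[4-(benzyloxy)phenyl]propane-1,3-dione | CC(C)=CCc1c(OCc2ccccc2)cc(Br)c(C(=O)C(OCc2ccccc2)C(=O)c2ccc(OCc3ccccc3)cc2)c1OCc1ccccc1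
A3 | alternative 2 | 5,7-bis(benzyloxy)-2-[4-(benzyloxy)phenyl]-3-hydroxy-6-(3-hydroxy-3-methylbutyl)chroman-4-one (racemic, mixture of diastereomers) | CC(C)(O)CCc1c(OCc2ccccc2)cc2OC(c3ccc(OCc4ccccc4)cc3)C(O)C(=O)c2c1OCc1ccccc1
A4 | alternative 2 | 2-[3,5-bis(benzyloxy)-2-formyl-4-(3-hydroxy-3-methylbutyl)phenoxy]-2-[4-(benzyloxy)phenyl]acetaldehyde (racemic) | CC(C)(O)CCc1c(OCc2ccccc2)cc(OC(C=O)c2ccc(OCc3ccccc3)cc2)c(C=O)c1OCc1ccccc1
A5 | alternative 3 | 3-(benzyloxy)-2-[4-(benzyloxy)phenyl]-5-hydroxy-6-[3-methyl-3-(triethylsilyloxy)butyl]-7-(triisopropylsilyloxy)-4H-chromen-4-one | CC[Si](CC)(CC)OC(C)(C)CCc1c(O[Si](C(C)C)(C(C)C)C(C)C)cc2oc(-c3ccc(OCc4ccccc4)cc3)c(OCc3ccccc3)c(=O)c2c1O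
A6 | alternative 3 | 3-(benzyloxy)-2-[4-(benzyloxy)phenyl]-6-(2-diazoacetyl)-4H-pyran-4-one | [N-]=[N+]=CC(=O)c1cc(=O)c(OCc2ccccc2)c(-c2ccc(OCc3ccccc3)cc2)o1
A7 | alternative 3 | triethyl{[2-methyl-6-(triisopropylsilyloxy)hex-5-yn-2-yl]oxy}silane | CC[Si](CC)(CC)OC(C)(C)CCC#CO[Si](C(C)C)(C(C)C)C(C)C
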